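The product I keep books on is open intermediate, which substrate gives and which second intermediate carries on to target.

    substrate → open intermediate (k1 = 0.127 s⁻¹)
    partner → second intermediate (k2 = 0.0746 s⁻¹)
    2 second intermediate → homo product (k3 = 22.4 M⁻¹ s⁻¹)
    open intermediate + second intermediate → target (k4 = 32.9 M⁻¹ s⁻¹)

in all of them: substrate 0.079 M

| run | partner | remark | time |
|---|---|---|---|
| autumn | 1.00 equiv | one stirred flow tank at steady state, fed with the mixture as stated, mean residence time 12 s |  |
| dusk | 1.00 equiv | one stirred flow tank at steady state, fed with the mixture as stated, mean residence time 36.0 s |  |
| winter | 1.00 equiv | everything together in a closed stirred flask, run for 12 s | 12 s |
| noon | 1.00 equiv (fed, over 6.00 s) | a stirred flask in which partner is dosed at a steady rate over 6.00 s without added volume, worked up at 12 s | 12 s |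

* the set-up with the highest amount of open intermediate at the outlet or at the end, in percent of the substrate put in ("none" if the first two lie within 2 percentage points) (autumn / dusk / winter / noon / none)
* amount of open intermediate at the outlet or at the end, in percent of the substrate put in, autumn
* amount of open intermediate at the outlet or at the end, in percent of the substrate put in, dusk
* amount of open intermediate at the outlet or at the end, in percent of the substrate put in, winter
* amount of open intermediate at the outlet or at the end, in percent of the substrate put in, noon

- a step written with two of one species runs at k times the square of its concentration and takes two of it each time
- the stated concentrations are those of everything mixed, before any reaction; amounts are the same in each set-up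
- the feed brings no volume worth counting
- run time (winter): 12 s

- Substrate and partner are charged equally, so either can serve as the limiting reagent, and I enter every mole in percent of the substrate charged.
- The first entry is what has not yet turned. Substrate has a half-life of 5.5 s and partner one of 9.3 s, so in 12 s substrate passes 2.18 half-lives, more than the 1.29 of partner. In winter this leaves 21.8% of the substrate and 40.9% of the partner.
- The second entry is turned partner. Each mole gives one second intermediate, which becomes target one for one, goes to homo product two per turn, or stands unreacted. Each target also uses one turned substrate.
- The books close at equal charges: [open intermediate] = partner left − substrate left + 2[homo product] + [second intermediate]. I call partner left minus substrate left, 19.1% in winter, the floor: the open intermediate standing if every turned partner were captured.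
- The same books hold at a tank outlet, where a reagent's fraction left is lifetime/(lifetime + residence time). The floor is then 13.1% in autumn and 9.19% in dusk.
- In noon, the dose over 6.00 s keeps more partner unturned than in winter, and the floor is 29.7%. That is the highest of the four, so I pick noon, though I leave the diverted entries unreckoned.
- The forecast, a rough mental estimate, picks noon with 25.6%, 22.4%, 34.8% and 38.7% for autumn, dusk, winter and noon, on the ground that “holding the partner back early lets it build up before capture starts”.
- The simulation gives noon as best, with 25.6%, 22.4%, 34.8% and 38.8% in the same order.
- The main reason noon holds 38.8% of open intermediate is the stop at 12 s: left for ten times as long, it holds 10.7%. Slow dosing is part of why noon leads: given at once, the partner leaves 34.8% of open intermediate instead of 38.8%. In the books, the floor rises from 19.1% in winter to 29.7% in noon, while the diverted entries are smaller, 9.09% in noon against 15.7% in winter, so the lead is 4 percentage points. In the neighbour of winter with substrate at 0.020 M, the floor stays 19.1%, the diverted entries reach 25.5%, and open intermediate stands at 44.6%.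

(The constants used here stand for no real mixture; the flask was simulated.)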